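**Retrosynthetic overview**
1. The strategy rests on the 2H-pyran ring (O1, C2, C3=C4, C4a, C8a): it is the dehydrogenated, ring-closed form of an E-trisubstituted allyl unit bound to C4a next to the phenolic oxygen, so the ring and the C2 stereocentre lie two hydrogens above an ortho-polyprenyl phenol with no stereocentre at that carbon.
2. Target <= its 6-O-acetate <= (O1–C2 disconnection, the only ring formed) 4-O-acetyl-2-methyl-6-polyprenylhydroquinone, by flavoenzyme dehydrogenation of the benzylic CH2 and oxa-6π electrocyclisation.
3. Aryl–C1 disconnection: an arylcopper from a regiodefined 2-bromo-6-methylhydroquinone (O1 as 1-ethoxyethyl acetal, O4 as TBS ether; made from 4-hydroxy-3-methylbenzaldehyde by bromination and Dakin oxidation) plus the C20 allylic bromide.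
4. C8–C9 disconnection: copper-catalysed allylation of (S)-3,7-dimethyloct-6-en-1-yn-3-ol (from geraniol by Sharpless epoxidation and epoxy chloride fragmentation; it carries the carbinol stereocentre) with 8-bromogeranyl acetate (from geranyl acetate, SeO2), then trans-hydroalumination to the 9E alkene.

Key step: step 17

Remark: chain carbons are counted C1–C16 from the carbon that becomes bonded to the arene, and the acetal carbon of the 1-ethoxyethyl group is not controlled, so every compound carrying it is a mixture of both configurations at that carbon only.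

**Step 1**
Reactants: 1 geraniol
Product: 2 [(2S,3S)-3-methyl-3-(4-methylpent-3-en-1-yl)oxiran-2-yl]methanol ((2S,3S)-2,3-epoxygeraniol)
Conditions: Ti(OiPr)4 (5 mol%), L-(+)-diethyl tartrate (6 mol%), t-BuOOH, 4 Å molecular sieves, CH2Cl2, −20 °C
Reagents that add atoms: tert-butyl hydroperoxide, CC(C)(C)OO
Why: Sharpless asymmetric epoxidation, in which the titanium tartrate complex binds the allylic hydroxyl, epoxidises only the 2,3-alkene and, with the L-(+)-tartrate ligand, should select the alkene face that gives the (2S,3S)-epoxide, so that C3, the later carbinol carbon of the side chain, is set here.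

**Step 2**
Reactants: 2 (2S,3S)-2,3-epoxygeraniol
Product: 3 (2S,3R)-3-(chloromethyl)-2-methyl-2-(4-methylpent-3-en-1-yl)oxirane
Conditions: PPh3, CCl4, NaHCO3, reflux
Reagents that add atoms: tetrachloromethane, ClC(Cl)(Cl)Cl
Why: Appel chlorination should replace the primary hydroxyl by chloride through SN2 attack on the oxyphosphonium salt under buffered, non-acidic conditions that leave the epoxide, the alkene and both stereocentres untouched (the descriptor at the CH carbon changes only because of the new substituent priority).

**Step 3**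
Reactants: 3 epoxy chloride
Product: 5 (3S)-3,7-dimethyloct-6-en-1-yn-3-ol, via chlorovinyl carbinol 4 (not isolated)
Conditions: n-BuLi (3.2 equiv), THF, −40 → 0 °C; aq. NH4Cl
Reagents that add atoms: none
Why: Base-induced fragmentation of a 2,3-epoxy chloride, in which lithiation next to chlorine opens the epoxide by beta-elimination to the chlorovinyl alkoxide, a second equivalent of base eliminates HCl to the alkyne and a third deprotonates it, never breaks the C3–O bond, so the S configuration should be carried over unchanged.

**Step 4**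
Reactants: 6 geranyl acetate
Product: 7 (2E,6E)-8-hydroxy-3,7-dimethylocta-2,6-dien-1-yl acetate
Conditions: SeO2 (10 mol%), t-BuOOH, salicylic acid (10 mol%), CH2Cl2, rt
Reagents that add atoms: selenium dioxide, O=[Se]=O (catalytic oxygen carrier); tert-butyl hydroperoxide, CC(C)(C)OO (terminal oxygen source)
Why: Catalytic SeO2 allylic oxidation (ene reaction followed by [2,3]-sigmatropic shift) should attack the electron-richer terminal alkene, the 2,3-alkene being deactivated by the allylic acetate, and oxidise the methyl group trans to the chain, which gives the E-allylic alcohol.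

**Step 5**
Reactants: 7 hydroxy acetate
Product: 8 (2E,6E)-8-bromo-3,7-dimethylocta-2,6-dien-1-yl acetate
Conditions: CBr4, PPh3, CH2Cl2, 0 °C
Reagents that add atoms: tetrabromomethane, BrC(Br)(Br)Br
Why: Appel bromination at 0 °C should convert the primary allylic alcohol into the bromide by direct SN2 displacement without allylic transposition or loss of the 6E geometry, and the allylic acetate is inert.

**Step 6**
Reactants: 5 (3S)-3,7-dimethyloct-6-en-1-yn-3-ol and 8 bromo acetate
Product: 9 (2E,6E,11S)-11-hydroxy-3,7,11,15-tetramethylhexadeca-2,6,14-trien-9-yn-1-yl acetate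
Conditions: CuI (10 mol%), Bu4NI (10 mol%), K2CO3, DMF, rt, degassed
Reagents that add atoms: none
Why: Copper-catalysed allylation of a terminal alkyne, in which the copper acetylide formed with K2CO3 should displace the primary allylic bromide at its CH2 terminus (SN2 mode) to form C8–C9 with retention of the 6E geometry, tolerates the free tertiary hydroxyl and does not ionise the allylic acetate.

**Step 7**
Reactants: 9 enyne hydroxy acetate
Product: 11 (2E,6E,9E,11S)-3,7,11,15-tetramethylhexadeca-2,6,9,14-tetraene-1,11-diol, via enynediol 10 (not isolated)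
Conditions: NaAlH2(OCH2CH2OMe)2 (Red-Al, 4 equiv), THF, 0 °C → rt; aq. potassium sodium tartrate
Reagents that add atoms: none
Why: The hydride first cleaves the acetate reductively and then effects the trans-hydroalumination of the propargylic alcohol, in which the tertiary alkoxide binds aluminium and delivers hydride to C9 so that protonolysis of the cyclic alkenylalanate should give the 9E alkene only, while the isolated trisubstituted alkenes are not reduced.

**Step 8**
Reactants: 11 diol
Product: 13 (2E,6E,9E,11S)-1-bromo-3,7,11,15-tetramethylhexadeca-2,6,9,14-tetraen-11-ol, via allylic mesylate 12 (not isolated)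
Conditions: MsCl, Et3N, THF, −40 °C; then LiBr, THF, −40 → 0 °C
Reagents that add atoms: lithium bromide, [Li+].[Br-]
Why: Selective sulfonylation of the unhindered primary allylic hydroxyl at low temperature (the tertiary hydroxyl is too hindered to react) followed by SN2 displacement with bromide should give the primary allylic bromide without acid, so the tertiary allylic alcohol and all alkene geometries survive.

**Step 9**
Reactants: 13 bromo alcohol
Product: 14 {[(2E,6E,9E,11S)-1-bromo-3,7,11,15-tetramethylhexadeca-2,6,9,14-tetraen-11-yl]oxy}triethylsilane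
Conditions: TESOTf, 2,6-lutidine, CH2Cl2, −78 °C
Reagents that add atoms: triethylsilyl trifluoromethanesulfonate, CC[Si](CC)(CC)OS(=O)(=O)C(F)(F)F
Why: Silylation with a silyl triflate and a hindered, non-nucleophilic base should mask the tertiary hydroxyl, the only acidic proton of the chain, before the organometallic coupling, and the allylic bromide does not react under these conditions.

**Step 10**
Reactants: 15 4-hydroxy-3-methylbenzaldehyde
Product: 16 3-bromo-4-hydroxy-5-methylbenzaldehyde
Conditions: Br2, AcOH, rt
Reagents that add atoms: bromine, BrBr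
Why: Electrophilic aromatic bromination should occur at the only free position ortho to the hydroxyl (also meta to the formyl group), which fixes the halogen next to the oxygen that will carry the chain and avoids the regiochemical ambiguity of metalating a symmetrically protected 2-methylhydroquinone.

**Step 11**
Reactants: 16 bromo aldehyde
Product: 18 2-bromo-6-methylbenzene-1,4-diol, via aryl formate 17 (not isolated)
Conditions: H2O2 (30% aq.), NaOH, H2O/THF, 0 °C → rt, N2; then aq. HCl
Reagents that add atoms: hydrogen peroxide, OO
Why: Dakin oxidation, in which hydroperoxide adds to the aldehyde of the para-hydroxybenzaldehyde, the electron-rich aryl group migrates to oxygen and the formate is saponified in the same flask, should give the hydroquinone with the substitution pattern already defined.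

**Step 12**
Reactants: 18 2-bromo-6-methylbenzene-1,4-diol
Product: 19 2-bromo-4-[(tert-butyldimethylsilyl)oxy]-6-methylphenol
Conditions: TBSCl (1.0 equiv), imidazole, CH2Cl2, 0 °C
Reagents that add atoms: tert-butyldimethylsilyl chloride, CC(C)(C)[Si](C)(C)Cl
Why: Silylation under steric control should take place only at O4, whose two ortho positions are free, because the O1 hydroxyl lies between bromine and methyl.

**Step 13**
Reactants: 19 mono-TBS ether
Product: 20 tert-butyl[3-bromo-4-(1-ethoxyethoxy)-5-methylphenoxy]dimethylsilane
Conditions: ethyl vinyl ether, PPTS (cat.), CH2Cl2, rt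
Reagents that add atoms: ethyl vinyl ether, C=COCC
Why: Acid-catalysed addition of the phenol to the vinyl ether should give the 1-ethoxyethyl acetal, a group that tolerates aryllithium chemistry and is later removed by very mild acid, while the aryl silyl ether is stable to PPTS.

**Step 14**
Reactants: 20 aryl bromide (1.5 equiv) and 14 chain bromide
Product: 23 tert-butyl{4-(1-ethoxyethoxy)-3-methyl-5-[(2E,6E,9E,11S)-3,7,11,15-tetramethyl-11-(triethylsilyloxy)hexadeca-2,6,9,14-tetraen-1-yl]phenoxy}dimethylsilane, via aryllithium 21 (not isolated), via arylcopper 22 (not isolated)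
Conditions: n-BuLi, THF, −78 °C; CuBr·SMe2, −78 → −40 °C; then 14, −78 → 0 °C
Reagents that add atoms: none
Why: Bromine–lithium exchange, transmetalation to the arylcopper and SN2 substitution of the primary allylic bromide at C1 (the fully substituted gamma carbon disfavours SN2' attack) should form the aryl–C1 bond with retention of the 2E geometry, the halogen defining the site of metalation, the meta silyl ether being unable to undergo retro-Brook migration and the chain carrying no acidic proton.

**Step 15**
Reactants: 23 coupled bis-silyl ether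
Product: 25 4-(1-ethoxyethoxy)-3-[(2E,6E,9E,11S)-11-hydroxy-3,7,11,15-tetramethylhexadeca-2,6,9,14-tetraen-1-yl]-5-methylphenyl acetate, via phenol 24 (not isolated)
Conditions: Bu4NF, THF, 0 °C → rt; then AcOH, pyridine, Ac2O, 0 °C → rt
Reagents that add atoms: acetic anhydride, CC(=O)OC(C)=O
Why: Fluoride should cleave both the aryl TBS and the tertiary TES ether, and after buffering the unhindered phenol is acetylated by Ac2O/pyridine, conditions under which a tertiary alcohol is not acylated (no DMAP) and the acetal on O1 is stable.

**Step 16**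
Reactants: 25 acetal acetate
Product: 26 4-hydroxy-3-[(2E,6E,9E,11S)-11-hydroxy-3,7,11,15-tetramethylhexadeca-2,6,9,14-tetraen-1-yl]-5-methylphenyl acetate
Conditions: PPTS (cat.), MeOH, 0 °C → rt
Reagents that add atoms: none
Why: Transacetalisation to methanol under pyridinium catalysis should release the phenol at an acidity too low to ionise the tertiary allylic alcohol, to cyclise the ortho-allyl phenol to a chroman or to methanolyse the aryl acetate.

**Step 17**
Reactants: 26 hydroquinone 4-monoacetate
Product: 28 (2S)-2-[(3E,6E,8S)-8-hydroxy-4,8,12-trimethyltrideca-3,6,11-trien-1-yl]-2,8-dimethyl-2H-chromen-6-yl acetate, via ortho-quinone methide 27 (not isolated)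
Conditions: FAD-dependent berberine-bridge-enzyme-like oxidocyclase variant (from screening and directed evolution of a daurichromenic acid synthase scaffold), air, catalase, phosphate buffer pH 6.5, DMSO (5% v/v), 30 °C
Reagents that add atoms: none
Why: Proposed new method: the enzyme-bound flavin should accept hydride at N5 from the benzylic and allylic C1 methylene of 26 (the future C4) while an active-site base takes the proton of the free ortho phenol, which gives the ortho-quinone methide 27 conjugated to the E-configured C2=C3 alkene of the chain, and O2 reoxidises the reduced flavin; the closest known reaction type is the oxidative cyclisation of ortho-polyprenyl resorcylic acids to 2-alkyl-2-methyl-2H-chromenes by FAD oxidocyclases of the berberine bridge enzyme family (daurichromenic acid synthase, cannabichromenic acid synthase), which has not been shown for a hydroquinone monoacetate lacking the carboxylate, so a variant would have to be found by screening and directed evolution. The pyran ring then closes by a thermal, disrotatory oxa-6π electrocyclisation of the 1-oxatriene O=C8a–C4a=C4–C3=C2, in which the carbonyl oxygen bonds to chain carbon C3, the new C2. The new stereocentre C2 is controlled by the enzyme alone: the alkene geometry is fixed as E in the substrate, so the helical sense in which the active site holds the oxatriene decides which face of C2 the oxygen reaches, and a variant enforcing the helix that leads to 2S is needed because a released quinone methide would close without facial preference. The step needs site selectivity for one C–H oxidation and facial selectivity in the ring closure; the substrate secures the first because it has a single benzylic methylene beside a free phenol, its distal oxygen is acetylated so that oxidation to the para-quinone is blocked, and its 11S tertiary alcohol has no carbinol hydrogen, whereas the second must come from the protein.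

**Step 18**
Reactants: 28 chromenyl acetate
Product: 29 (2S)-2-[(3E,6E,8S)-8-hydroxy-4,8,12-trimethyltrideca-3,6,11-trien-1-yl]-2,8-dimethyl-2H-chromen-6-ol (CNP0155965.1)
Conditions: K2CO3 (cat.), MeOH, 0 °C, argon
Reagents that add atoms: none
Why: Base-catalysed transesterification should methanolyse the aryl acetate rapidly under conditions to which the 2H-chromene, the tertiary allylic alcohol and both stereocentres are inert, air being excluded to protect the electron-rich chromenol.

**Compound list**
1 | geraniol, (2E)-3,7-dimethylocta-2,6-dien-1-ol | CC(C)=CCC/C(C)=C/CO | starting material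
2 | [(2S,3S)-3-methyl-3-(4-methylpent-3-en-1-yl)oxiran-2-yl]methanol | CC(C)=CCC[C@]1(C)O[C@H]1CO | intermediate
3 | (2S,3R)-3-(chloromethyl)-2-methyl-2-(4-methylpent-3-en-1-yl)oxirane | CC(C)=CCC[C@]1(C)O[C@H]1CCl | intermediate
4 | (3S)-1-chloro-3,7-dimethylocta-1,6-dien-3-ol, present as its lithium alkoxide, alkene geometry not defined (not isolated) | CC(C)=CCC[C@](C)(O)C=CCl | intermediate
5 | (3S)-3,7-dimethyloct-6-en-1-yn-3-ol | CC(C)=CCC[C@](C)(O)C#C | intermediate
6 | geranyl acetate, (2E)-3,7-dimethylocta-2,6-dien-1-yl acetate | CC(C)=CCC/C(C)=C/COC(C)=O | starting material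
7 | (2E,6E)-8-hydroxy-3,7-dimethylocta-2,6-dien-1-yl acetate | OC/C(C)=C/CC/C(C)=C/COC(C)=O | intermediate
8 | (2E,6E)-8-bromo-3,7-dimethylocta-2,6-dien-1-yl acetate | BrC/C(C)=C/CC/C(C)=C/COC(C)=O | intermediate
9 | (2E,6E,11S)-11-hydroxy-3,7,11,15-tetramethylhexadeca-2,6,14-trien-9-yn-1-yl acetate | CC(C)=CCC[C@](C)(O)C#CC/C(C)=C/CC/C(C)=C/COC(C)=O | intermediate
10 | (2E,6E,11S)-3,7,11,15-tetramethylhexadeca-2,6,14-trien-9-yne-1,11-diol (not isolated) | CC(C)=CCC[C@](C)(O)C#CC/C(C)=C/CC/C(C)=C/CO | intermediate
11 | (2E,6E,9E,11S)-3,7,11,15-tetramethylhexadeca-2,6,9,14-tetraene-1,11-diol | CC(C)=CCC[C@](C)(O)/C=C/C/C(C)=C/CC/C(C)=C/CO | intermediate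
12 | (2E,6E,9E,11S)-11-hydroxy-3,7,11,15-tetramethylhexadeca-2,6,9,14-tetraen-1-yl methanesulfonate (not isolated) | CC(C)=CCC[C@](C)(O)/C=C/C/C(C)=C/CC/C(C)=C/COS(C)(=O)=O | intermediate
13 | (2E,6E,9E,11S)-1-bromo-3,7,11,15-tetramethylhexadeca-2,6,9,14-tetraen-11-ol | CC(C)=CCC[C@](C)(O)/C=C/C/C(C)=C/CC/C(C)=C/CBr | intermediate
14 | {[(2E,6E,9E,11S)-1-bromo-3,7,11,15-tetramethylhexadeca-2,6,9,14-tetraen-11-yl]oxy}triethylsilane | CC(C)=CCC[C@](C)(O[Si](CC)(CC)CC)/C=C/C/C(C)=C/CC/C(C)=C/CBr | intermediate
15 | 4-hydroxy-3-methylbenzaldehyde | Cc1cc(C=O)ccc1O | starting material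
16 | 3-bromo-4-hydroxy-5-methylbenzaldehyde | Cc1cc(C=O)cc(Br)c1O | intermediate
17 | 3-bromo-4-hydroxy-5-methylphenyl formate (not isolated) | Cc1cc(OC=O)cc(Br)c1O | intermediate
18 | 2-bromo-6-methylbenzene-1,4-diol | Cc1cc(O)cc(Br)c1O | intermediate
19 | 2-bromo-4-[(tert-butyldimethylsilyl)oxy]-6-methylphenol | Cc1cc(O[Si](C)(C)C(C)(C)C)cc(Br)c1O | intermediate
20 | tert-butyl[3-bromo-4-(1-ethoxyethoxy)-5-methylphenoxy]dimethylsilane (acetal carbon racemic) | CCOC(C)Oc1c(C)cc(O[Si](C)(C)C(C)(C)C)cc1Br | intermediate
21 | [5-(tert-butyldimethylsilyloxy)-2-(1-ethoxyethoxy)-3-methylphenyl]lithium (not isolated) | CCOC(C)Oc1c(C)cc(O[Si](C)(C)C(C)(C)C)cc1[Li] | intermediate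
22 | [5-(tert-butyldimethylsilyloxy)-2-(1-ethoxyethoxy)-3-methylphenyl]copper (not isolated) | CCOC(C)Oc1c(C)cc(O[Si](C)(C)C(C)(C)C)cc1[Cu] | intermediate
23 | tert-butyl{4-(1-ethoxyethoxy)-3-methyl-5-[(2E,6E,9E,11S)-3,7,11,15-tetramethyl-11-(triethylsilyloxy)hexadeca-2,6,9,14-tetraen-1-yl]phenoxy}dimethylsilane (both configurations at the acetal carbon) | CC(C)=CCC[C@](C)(O[Si](CC)(CC)CC)/C=C/C/C(C)=C/CC/C(C)=C/Cc1cc(O[Si](C)(C)C(C)(C)C)cc(C)c1OC(C)OCC | intermediate
24 | 4-(1-ethoxyethoxy)-3-[(2E,6E,9E,11S)-11-hydroxy-3,7,11,15-tetramethylhexadeca-2,6,9,14-tetraen-1-yl]-5-methylphenol (not isolated) | CC(C)=CCC[C@](C)(O)/C=C/C/C(C)=C/CC/C(C)=C/Cc1cc(O)cc(C)c1OC(C)OCC | intermediate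
25 | 4-(1-ethoxyethoxy)-3-[(2E,6E,9E,11S)-11-hydroxy-3,7,11,15-tetramethylhexadeca-2,6,9,14-tetraen-1-yl]-5-methylphenyl acetate | CC(C)=CCC[C@](C)(O)/C=C/C/C(C)=C/CC/C(C)=C/Cc1cc(OC(C)=O)cc(C)c1OC(C)OCC | intermediate
26 | 4-hydroxy-3-[(2E,6E,9E,11S)-11-hydroxy-3,7,11,15-tetramethylhexadeca-2,6,9,14-tetraen-1-yl]-5-methylphenyl acetate | CC(C)=CCC[C@](C)(O)/C=C/C/C(C)=C/CC/C(C)=C/Cc1cc(OC(C)=O)cc(C)c1O | intermediate
27 | ortho-quinone methide: 4-acetoxy-2-methyl-6-[(1Z,2E,6E,9E,11S)-11-hydroxy-3,7,11,15-tetramethylhexadeca-2,6,9,14-tetraen-1-ylidene]cyclohexa-2,4-dien-1-one, enzyme-bound (not isolated) | CC(C)=CCC[C@](C)(O)/C=C/C/C(C)=C/CC/C(C)=C/C=C1/C=C(OC(C)=O)C=C(C)C1=O | intermediate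
28 | (2S)-2-[(3E,6E,8S)-8-hydroxy-4,8,12-trimethyltrideca-3,6,11-trien-1-yl]-2,8-dimethyl-2H-chromen-6-yl acetate | CC(C)=CCC[C@](C)(O)/C=C/C/C(C)=C/CC[C@@]1(C)C=Cc2cc(OC(C)=O)cc(C)c2O1 | intermediate
29 | (2S)-2-[(3E,6E,8S)-8-hydroxy-4,8,12-trimethyltrideca-3,6,11-trien-1-yl]-2,8-dimethyl-2H-chromen-6-ol | CC(C)=CCC[C@](C)(O)/C=C/C/C(C)=C/CC[C@@]1(C)C=Cc2cc(O)cc(C)c2O1 | target

**Step count**
Total: 18 steps. Longest linear sequence: 12 steps (steps 1–3, 6–9 and 14–18, from geraniol).

**Steps most likely to fail**

Step 17. No enzyme variant may accept the acetylated hydroquinone. The quinone methide may also leave the active site and close without facial control, or oxidation may start at another position. Fallback with known chemistry, setting out from 26: cyclodehydrogenation with DDQ (benzene, rt → 60 °C), the established chemical route from ortho-prenylphenols to 2H-chromenes through the same quinone methide. It would give 28 together with its C2 epimer, (2R)-2-[(3E,6E,8S)-8-hydroxy-4,8,12-trimethyltrideca-3,6,11-trien-1-yl]-2,8-dimethyl-2H-chromen-6-yl acetate F1. The two are diastereomers and would be separated by preparative HPLC on a polysaccharide chiral stationary phase. The 2S isomer comes back to the route at 28.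

Step 14. The arylcopper may attack the gamma carbon (SN2' mode), the 2E geometry may erode through allylcopper intermediates, or the aryl metal may be protonated before it couples. Fallback, setting out from 20: bromine–lithium exchange (n-BuLi, THF, −78 °C) and quenching of 21 with Bu3SnCl would give tributyl[5-(tert-butyldimethylsilyloxy)-2-(1-ethoxyethoxy)-3-methylphenyl]stannane F2. Stille coupling of F2 with 14 (Pd2(dba)3, AsPh3, THF, 50 °C) joins the aryl group to the less hindered allyl terminus with retention of alkene geometry under neutral conditions. It comes back to the route at 23.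

Step 6. The copper acetylide may attack the monosubstituted gamma carbon of 8, or the base may isomerise the skipped enyne to allenic or conjugated products. Fallback, setting out from 5 and 8 and bypassing steps 7–9:
- silylation of 5 (TESCl, imidazole, DMF) to triethyl{[(3S)-3,7-dimethyloct-6-en-1-yn-3-yl]oxy}silane F3;
- hydrozirconation with Cp2Zr(H)Cl (THF, rt) to the E-alkenylzirconocene, chlorobis(cyclopentadienyl)[(1E,3S)-3,7-dimethyl-3-(triethylsilyloxy)octa-1,6-dien-1-yl]zirconium F4;
- Negishi-type coupling of F4 with 8 (Pd(PPh3)4 cat., THF, rt), in which zerovalent palladium ionises the allylic bromide far faster than the allylic acetate and the alkenyl group is delivered to the primary terminus, to give (2E,6E,9E,11S)-3,7,11,15-tetramethyl-11-(triethylsilyloxy)hexadeca-2,6,9,14-tetraen-1-yl acetate F5 with the 9E alkene already in place;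
- methanolysis (K2CO3, MeOH) to (2E,6E,9E,11S)-3,7,11,15-tetramethyl-11-(triethylsilyloxy)hexadeca-2,6,9,14-tetraen-1-ol F6;
- Appel bromination (CBr4, PPh3, CH2Cl2, 0 °C), which comes back to the route at 14.

**Further compounds**
F1 | step 17 | (2R)-2-[(3E,6E,8S)-8-hydroxy-4,8,12-trimethyltrideca-3,6,11-trien-1-yl]-2,8-dimethyl-2H-chromen-6-yl acetate | CC(C)=CCC[C@](C)(O)/C=C/C/C(C)=C/CC[C@]1(C)C=Cc2cc(OC(C)=O)cc(C)c2O1
F2 | step 14 | tributyl[5-(tert-butyldimethylsilyloxy)-2-(1-ethoxyethoxy)-3-methylphenyl]stannane | CCCC[Sn](CCCC)(CCCC)c1cc(O[Si](C)(C)C(C)(C)C)cc(C)c1OC(C)OCC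
F3 | step 6 | triethyl{[(3S)-3,7-dimethyloct-6-en-1-yn-3-yl]oxy}silane | CC(C)=CCC[C@](C)(O[Si](CC)(CC)CC)C#C
F4 | step 6 | chlorobis(cyclopentadienyl)[(1E,3S)-3,7-dimethyl-3-(triethylsilyloxy)octa-1,6-dien-1-yl]zirconium | CC(C)=CCC[C@](C)(O[Si](CC)(CC)CC)/C=C/[Zr](Cl)(C1C=CC=C1)C1C=CC=C1
F5 | step 6 | (2E,6E,9E,11S)-3,7,11,15-tetramethyl-11-(triethylsilyloxy)hexadeca-2,6,9,14-tetraen-1-yl acetate | CC(C)=CCC[C@](C)(O[Si](CC)(CC)CC)/C=C/C/C(C)=C/CC/C(C)=C/COC(C)=O
F6 | step 6 | (2E,6E,9E,11S)-3,7,11,15-tetramethyl-11-(triethylsilyloxy)hexadeca-2,6,9,14-tetraen-1-ol | CC(C)=CCC[C@](C)(O[Si](CC)(CC)CC)/C=C/C/C(C)=C/CC/C(C)=C/CO
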